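**Plan**

1. Retrosynthesis: the two aryl O–CH3 bonds at C5 and C7 are cut first, then C4a–C5 of ring A, then O1–C8a of ring C, then C4–C4a and finally C8–C8a. This leaves an aryl β-keto ester (C2–C4), an acetyl unit (C4a, C8a) and an acetoacetate-derived dioxinone (C5–C8).
2. Enabling feature: ring A carries oxygen on C5 and C7 and is fused at C4a–C8a to ring C, whose O1–C8a=C4a–C4=O unit is a vinylogous ester with a nucleophilic C4a. C5–C8 can therefore sit on C8a as a dioxinone-masked acetoacetyl chain that folds back onto C4a.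
3. Forward: the trimethoxyphenyl ring is bought; C8–C8a and C4–C4a join the chain; ring C closes by cyclodehydration (O1–C8a); ring A closes last by acylketene cyclisation and aromatisation (C4a–C5); the two phenols are then methylated.
4. Stereochemistry: C2, the only stereocentre, is set as S by catalyst-controlled asymmetric transfer hydrogenation of the aryl ketone, and its C–O bond is never broken afterwards.

Key step: step 7

Assumption: chromanone numbering (O1, C2–C4, C4a, C5–C8, C8a) is used for every atom that ends up in the target, and the 3,4,5-trimethoxyphenyl carbinol centre is taken as configurationally stable to the brief acid treatment of step 6, because the two meta methoxy groups and the β-carbonyl disfavour a benzylic cation.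

**Step 1**
Reactants: 1 2,2,6-trimethyl-4H-1,3-dioxin-4-one; 2 acetyl chloride
Product: 3 2,2-dimethyl-6-(2-oxopropyl)-4H-1,3-dioxin-4-one
Conditions: LiN(SiMe3)2 (1 equiv per 1), THF, −78 °C; then 2 (0.5 equiv), −78 °C; 1 M HCl
Reagents that add atoms: none
Why: Kinetic γ-deprotonation of 1 gives the lithium dienolate, which is C-acylated at the exocyclic carbon by the acid chloride (vinylogous Claisen-type acylation); half an equivalent of 2 is used because 3 is more acidic than 1 and consumes a second dienolate.

**Step 2**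
Reactants: 4 ethyl 3-oxo-3-(3,4,5-trimethoxyphenyl)propanoate
Product: 5 ethyl (3S)-3-hydroxy-3-(3,4,5-trimethoxyphenyl)propanoate
Conditions: RuCl[(S,S)-TsDPEN](p-cymene) (1 mol %), HCO2H/Et3N (5:2), DMF, 40 °C
Reagents that add atoms: none
Why: Noyori–Ikariya asymmetric transfer hydrogenation, in which the (S,S)-catalyst holds the aryl group under the η6-cymene by a CH/π contact and delivers hydride to the Re face of the aryl ketone, so the future C2 is set as S by catalyst control in the same sense as acetophenone gives (S)-1-phenylethanol.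

**Step 3**
Reactants: 5 ethyl (3S)-3-hydroxy-3-(3,4,5-trimethoxyphenyl)propanoate
Product: 6 ethyl (3S)-3-[(tert-butyldimethylsilyl)oxy]-3-(3,4,5-trimethoxyphenyl)propanoate
Conditions: TBSCl, imidazole, DMF, rt
Reagents that add atoms: tert-butyldimethylsilyl chloride, CC(C)(C)[Si](C)(C)Cl
Why: Imidazole-promoted silyl ether formation on a secondary benzylic alcohol is routine and blocks retro-aldol and alkoxide chemistry in steps 4 and 5.

**Step 4**
Reactants: 6 ethyl (3S)-3-[(tert-butyldimethylsilyl)oxy]-3-(3,4,5-trimethoxyphenyl)propanoate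
Product: 7 (3S)-3-[(tert-butyldimethylsilyl)oxy]-N-methoxy-N-methyl-3-(3,4,5-trimethoxyphenyl)propanamide
Conditions: MeNHOMe·HCl, i-PrMgCl, THF, −20 → 0 °C
Reagents that add atoms: N,O-dimethylhydroxylamine hydrochloride, CNOC.Cl
Why: Aminolysis of the ester by the chloromagnesium amide of N,O-dimethylhydroxylamine (Weinreb amide formation) is standard for β-silyloxy esters and leaves the β-stereocentre untouched.

**Step 5**
Reactants: 3 2,2-dimethyl-6-(2-oxopropyl)-4H-1,3-dioxin-4-one; 7 (3S)-3-[(tert-butyldimethylsilyl)oxy]-N-methoxy-N-methyl-3-(3,4,5-trimethoxyphenyl)propanamide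
Product: 8 6-[(6S)-6-[(tert-butyldimethylsilyl)oxy]-2,4-dioxo-6-(3,4,5-trimethoxyphenyl)hexyl]-2,2-dimethyl-4H-1,3-dioxin-4-one
Conditions: 3 (2 equiv), LiN(i-Pr)2 (commercial solution, 4 equiv), THF, −78 → −40 °C; then 7, −78 → −20 °C; 1 M HCl to pH 3
Reagents that add atoms: none
Why: Crossed Claisen condensation in which the 1,3-dicarbonyl dianion of 3 reacts at its terminal, more basic carbon with the Weinreb amide, whose chelated tetrahedral adduct prevents double addition, forming C4–C4a with the dioxinone intact.

**Step 6**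
Reactants: 8 6-[(6S)-6-[(tert-butyldimethylsilyl)oxy]-2,4-dioxo-6-(3,4,5-trimethoxyphenyl)hexyl]-2,2-dimethyl-4H-1,3-dioxin-4-one
Product: 10 (2S)-6-[(2,2-dimethyl-4-oxo-4H-1,3-dioxin-6-yl)methyl]-2-(3,4,5-trimethoxyphenyl)-2,3-dihydro-4H-pyran-4-one, via hydroxy diketone 9 (not isolated)
Conditions: HF·pyridine, THF, 0 °C → rt; then CF3CO2H (5 equiv), CH2Cl2, 0 °C
Reagents that add atoms: none
Why: Fluoride cleaves the silyl ether, and brief acid treatment drives hemiketalisation of the freed hydroxyl onto the 1,5-related ketone and dehydration to the vinylogous ester (cyclodehydration of a δ-hydroxy-β-diketone to a 2,3-dihydro-4H-pyran-4-one), which forms O1–C8a without breaking the C2–O bond so S is retained.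

**Step 7**
Reactants: 10 (2S)-6-[(2,2-dimethyl-4-oxo-4H-1,3-dioxin-6-yl)methyl]-2-(3,4,5-trimethoxyphenyl)-2,3-dihydro-4H-pyran-4-one
Product: 13 (2S)-5,7-dihydroxy-2-(3,4,5-trimethoxyphenyl)chroman-4-one, via acylketene 11 (not isolated), via cyclohexadienone 12 (not isolated)
Conditions: PhMe (about 2 mM), 110 °C, slow addition of 10 over several hours, Ar
Reagents that add atoms: none
Why: Proposed new method: at 110 °C the dioxinone of 10 undergoes the usual retro-[4+2] loss of acetone to acylketene 11, whose C7 ketone enolises towards the doubly activated C8 methylene so that C4a=C8a, C8=C7 and C6=C5(=O) form a dienylketene; thermal six-electron electrocyclisation of this triene, which in polar terms is C-acylation of the nucleophilic vinylogous-ester α-carbon C4a by the ketene carbon C5, makes the C4a–C5 bond and gives dienone 12, which tautomerises irreversibly to the aromatic 5,7-diol 13. The closest known reactions are the thermolysis of keto-dioxinones to acylketenes that are trapped intramolecularly and aromatised to resorcylates, and the 6π closure of dienylketenes to phenols as in the Danheiser benzannulation; closure of a dioxinone-derived acylketene onto C5 of a 2,3-dihydro-4H-pyran-4-one has no direct precedent. Ring A is the only ring formed and closes as a six-membered carbocycle by disrotatory 6π electrocyclisation (6-(enolendo)-exo-dig if viewed as an ionic acylation). No stereocentre is created, since C4a of 12 is lost on aromatisation, and C2 is safe because the medium is neutral and aprotic, so C3 is not enolised and O1 is not expelled. The selectivity required is intramolecular C-acylation over ketene dimerisation and over acylation of the phenols of 13 already formed, which slow addition at high dilution should secure, while O-acylation within the molecule is excluded because the C7 enol oxygen would have to close a four-membered ring, the C4 carbonyl oxygen an eight-membered ring, and O1 is a poorly nucleophilic vinylogous ester oxygen.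

**Step 8**
Reactants: 13 (2S)-5,7-dihydroxy-2-(3,4,5-trimethoxyphenyl)chroman-4-one
Product: 14 (2S)-5,7-dimethoxy-2-(3,4,5-trimethoxyphenyl)chroman-4-one
Conditions: MeI (excess), Ag2O, DMF, rt, dark
Reagents that add atoms: iodomethane, CI
Why: Purdie-type O-methylation with MeI on silver oxide should alkylate both phenols, the hydrogen-bonded 5-OH more slowly, under conditions too weakly basic to enolise C3 and open ring C by retro-oxa-Michael elimination, so C2 stays S.

**Compound list**

1 | 2,2,6-trimethyl-4H-1,3-dioxin-4-one | CC1=CC(=O)OC(C)(C)O1 | starting material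
2 | acetyl chloride | CC(=O)Cl | starting material
3 | 2,2-dimethyl-6-(2-oxopropyl)-4H-1,3-dioxin-4-one | CC(=O)CC1=CC(=O)OC(C)(C)O1 | intermediate
4 | ethyl 3-oxo-3-(3,4,5-trimethoxyphenyl)propanoate | CCOC(=O)CC(=O)c1cc(OC)c(OC)c(OC)c1 | starting material
5 | ethyl (3S)-3-hydroxy-3-(3,4,5-trimethoxyphenyl)propanoate | CCOC(=O)C[C@H](O)c1cc(OC)c(OC)c(OC)c1 | intermediate
6 | ethyl (3S)-3-[(tert-butyldimethylsilyl)oxy]-3-(3,4,5-trimethoxyphenyl)propanoate | CCOC(=O)C[C@H](O[Si](C)(C)C(C)(C)C)c1cc(OC)c(OC)c(OC)c1 | intermediate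
7 | (3S)-3-[(tert-butyldimethylsilyl)oxy]-N-methoxy-N-methyl-3-(3,4,5-trimethoxyphenyl)propanamide | CON(C)C(=O)C[C@H](O[Si](C)(C)C(C)(C)C)c1cc(OC)c(OC)c(OC)c1 | intermediate
8 | 6-[(6S)-6-[(tert-butyldimethylsilyl)oxy]-2,4-dioxo-6-(3,4,5-trimethoxyphenyl)hexyl]-2,2-dimethyl-4H-1,3-dioxin-4-one | CC1(C)OC(=O)C=C(CC(=O)CC(=O)C[C@H](O[Si](C)(C)C(C)(C)C)c2cc(OC)c(OC)c(OC)c2)O1 | intermediate
9 | 6-[(6S)-6-hydroxy-2,4-dioxo-6-(3,4,5-trimethoxyphenyl)hexyl]-2,2-dimethyl-4H-1,3-dioxin-4-one (hydroxy diketone, in equilibrium with its cyclic hemiketal) | CC1(C)OC(=O)C=C(CC(=O)CC(=O)C[C@H](O)c2cc(OC)c(OC)c(OC)c2)O1 | intermediate (not isolated)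
10 | (2S)-6-[(2,2-dimethyl-4-oxo-4H-1,3-dioxin-6-yl)methyl]-2-(3,4,5-trimethoxyphenyl)-2,3-dihydro-4H-pyran-4-one | O=C1C[C@@H](c2cc(OC)c(OC)c(OC)c2)OC(CC2=CC(=O)OC(C)(C)O2)=C1 | intermediate
11 | 4-[(2S)-4-oxo-2-(3,4,5-trimethoxyphenyl)-3,4-dihydro-2H-pyran-6-yl]buta-1-ene-1,3-dione (acylketene) | O=C=CC(=O)CC1=CC(=O)C[C@@H](c2cc(OC)c(OC)c(OC)c2)O1 | intermediate (not isolated)
12 | (2S)-7-hydroxy-2-(3,4,5-trimethoxyphenyl)-2,3-dihydro-4H-chromene-4,5(4aH)-dione (cyclohexadienone, C4a unassigned) | O=C1C=C(O)C=C2O[C@H](c3cc(OC)c(OC)c(OC)c3)CC(=O)C12 | intermediate (not isolated)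
13 | (2S)-5,7-dihydroxy-2-(3,4,5-trimethoxyphenyl)chroman-4-one | Oc1cc(O)c2c(c1)O[C@H](c1cc(OC)c(OC)c(OC)c1)CC2=O | intermediate
14 | (2S)-5,7-dimethoxy-2-(3,4,5-trimethoxyphenyl)chroman-4-one | COc1cc(OC)c2c(c1)O[C@H](c1cc(OC)c(OC)c(OC)c1)CC2=O | target

**Step count and risks**

Total steps: 8. Longest linear sequence: 7 steps (4 → 14, steps 2–8); step 1 is a one-step side branch that joins at step 5.

Steps most likely to fail:

Step 7 (labelled step). The acylketene may be consumed by dimerisation or by acylating phenols of product already formed faster than it closes onto C4a, or the enol geometry needed for the six-electron closure may be poorly populated. The fallback uses known chemistry, sets out from 4 and returns at 14. Heating 4 with phloroglucinol without solvent (Mentzer pyrone synthesis) should give 5,7-dihydroxy-2-(3,4,5-trimethoxyphenyl)-4H-chromen-4-one F1. Methylation with MeI and K2CO3 in refluxing acetone, where no stereocentre is at risk, should give 5,7-dimethoxy-2-(3,4,5-trimethoxyphenyl)-4H-chromen-4-one F2. Enantioselective hydrogenation of the C2=C3 bond with a chiral ruthenium N-heterocyclic carbene catalyst (Ru(cod)(2-methylallyl)2, SINpEt·HBF4, KOt-Bu, H2) is then run with the ligand antipode that leads to the 2S series; which antipode that is has to be assigned on the first run. Any over-reduced (2S)-5,7-dimethoxy-2-(3,4,5-trimethoxyphenyl)chroman-4-ol F3 is re-oxidised with Dess–Martin periodinane, so all material converges on 14.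

Step 6. Aldol-type attack of dioxinone C5 on the diketone (resorcylate formation) may compete with hemiketalisation, the dioxinone acetal may be lost in acid, or C2 may partly ionise. The fallback closes ring C before any dioxinone exists; it sets out from 7 and returns at 11 inside step 7.
- Crossed Claisen condensation of 7 with the dianion of tert-butyl acetoacetate (NaH, then n-BuLi, THF, 0 °C) should give tert-butyl (7S)-7-[(tert-butyldimethylsilyl)oxy]-3,5-dioxo-7-(3,4,5-trimethoxyphenyl)heptanoate F4.
- HF·pyridine followed by CF3CO2H in CH2Cl2 should remove the silyl group, cyclodehydrate and cleave the tert-butyl ester to 2-[(2S)-4-oxo-2-(3,4,5-trimethoxyphenyl)-3,4-dihydro-2H-pyran-6-yl]acetic acid F5, which is kept cold to avoid decarboxylation.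
- Coupling with Meldrum's acid (DCC, DMAP, CH2Cl2, 0 °C) should give 5-{[(2S)-4-oxo-2-(3,4,5-trimethoxyphenyl)-3,4-dihydro-2H-pyran-6-yl]acetyl}-2,2-dimethyl-1,3-dioxane-4,6-dione F6.
- Heating F6 in dilute toluene loses acetone and CO2 (the standard acylketene entry from acyl Meldrum's acids) and gives acylketene 11 directly.

Step 8. Enolisation at C3 with retro-oxa-Michael opening of ring C would erode the configuration at C2 and lead to chalcone ethers; the hydrogen-bonded 5-OH may be alkylated incompletely, or ring A may be C-methylated. The fallback replaces the single oxide-promoted alkylation by a staged sequence that uses the acidity difference of the two phenols; it sets out from 13 and returns at 14. Me3SiCHN2 in MeOH/toluene at rt should methylate only the free 7-OH and give (2S)-5-hydroxy-7-methoxy-2-(3,4,5-trimethoxyphenyl)chroman-4-one F7. The chelated 5-OH is then alkylated with trimethyloxonium tetrafluoroborate and 1,8-bis(dimethylamino)naphthalene in CH2Cl2, a base that cannot enolise C3, to give 14.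

**Further compounds**

F1 | step 7 | 5,7-dihydroxy-2-(3,4,5-trimethoxyphenyl)-4H-chromen-4-one | Oc1cc(O)c2c(c1)oc(-c1cc(OC)c(OC)c(OC)c1)cc2=O
F2 | step 7 | 5,7-dimethoxy-2-(3,4,5-trimethoxyphenyl)-4H-chromen-4-one | COc1cc(OC)c2c(c1)oc(-c1cc(OC)c(OC)c(OC)c1)cc2=O
F3 | step 7 | (2S)-5,7-dimethoxy-2-(3,4,5-trimethoxyphenyl)chroman-4-ol (C4 unassigned) | COc1cc(OC)c2c(c1)O[C@H](c1cc(OC)c(OC)c(OC)c1)CC2O
F4 | step 6 | tert-butyl (7S)-7-[(tert-butyldimethylsilyl)oxy]-3,5-dioxo-7-(3,4,5-trimethoxyphenyl)heptanoate | CC(C)(C)OC(=O)CC(=O)CC(=O)C[C@H](O[Si](C)(C)C(C)(C)C)c1cc(OC)c(OC)c(OC)c1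
F5 | step 6 | 2-[(2S)-4-oxo-2-(3,4,5-trimethoxyphenyl)-3,4-dihydro-2H-pyran-6-yl]acetic acid | OC(=O)CC1=CC(=O)C[C@@H](c2cc(OC)c(OC)c(OC)c2)O1
F6 | step 6 | 5-{[(2S)-4-oxo-2-(3,4,5-trimethoxyphenyl)-3,4-dihydro-2H-pyran-6-yl]acetyl}-2,2-dimethyl-1,3-dioxane-4,6-dione | CC1(C)OC(=O)C(C(=O)CC2=CC(=O)C[C@@H](c3cc(OC)c(OC)c(OC)c3)O2)C(=O)O1
F7 | step 8 | (2S)-5-hydroxy-7-methoxy-2-(3,4,5-trimethoxyphenyl)chroman-4-one | COc1cc(O)c2c(c1)O[C@H](c1cc(OC)c(OC)c(OC)c1)CC2=O
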